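## Analysis of the target

The target is the chain sulfate of an 8–5′ neolignan of the phenylcoumaran type. Its core is a 2,3-dihydrobenzofuran whose five-membered ring (O1, C2, C3, C3a, C7a) is fused to ring B, which carries a methoxy group at C7 and a 3-(sulfooxy)propyl chain at C5; C2 bears ring A (4-hydroxy-3-methoxyphenyl) and C3 a hydroxymethyl group. There are two adjacent stereocentres, C2 (S) and C3 (R), with ring A and the CH2OH arm trans on the furan ring; trans is also the more stable arrangement, so the real task is the absolute configuration. The sensitive groups are the primary alkyl hydrogen sulfate (very polar, open to acid-catalysed solvolysis, so it belongs at the end), the free phenol of ring A para to the benzylic C2–O1 bond (a quinone methide can open the ring in strongly basic or acidic media and erase C2), and that benzylic aryl ether itself, which is at risk under hydrogenolysis. Two primary alcohols are present and only the one at the end of the propyl chain is sulfated, so the two must be kept apart over the whole route. Both rings are electron-rich, which forbids strongly oxidising or electrophilic reagents late in the synthesis. The plan rests on the position of C2 between the phenolic oxygen O1 of ring B and the benzylic carbon C3: if C2 arrives with ring A as a one-carbon unit that is first a nucleophile (towards C3) and then an electrophile (towards O1), the bonds C2–C3 and O1–C2, the ring and both stereocentres are made in one operation.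

## Retrosynthetic reasoning

**Sulfate and final deprotection.** The sulfate O–S bond is cut first. Target 25 is traced to the sodium sulfate 23, which has the C3 arm as an acetate and the ring A phenol as a pivalate. Both esters fall in one transesterification, so the last step frees two hydroxyl groups without touching the sulfate monoester. 23 comes from alcohol 21 by O-sulfation. Placing these operations at the end keeps every earlier intermediate neutral and chromatographable, and only one hydroxyl group is free at the moment of sulfation.

**Telling the two alcohols apart.** The two primary alcohols are distinguished by their origin, not by a selective reaction. The chain oxygen is carried as a silyl ether from the second step (21 from 20 by desilylation). The C3 hydroxymethyl group appears late and is acetylated at once (20 from 19).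

**The C3 arm.** The CH2OH group of 19 is traced to the carboxylic acid 18, and 18 to the nitromethyl compound 17; the C–N bond is the one given up. A nitromethyl group is chosen because its precursor, a nitroalkene, is the acceptor the key step needs. The aldehyde oxidation level at C3 is avoided: there the α-hydrogen would be acidic and the ring B aryloxy group would sit in the β-position, an arrangement open to β-elimination and loss of both stereocentres. The acid is formed in a weakly acidic medium and reduced without base, so C3 should keep its configuration.

**The key disconnection.** In 17 the bonds O1–C2 and C2–C3 are cut together. This removes C2 with ring A as one piece, the benzylic carbon of sulfonium salt 14, and leaves ring B with its phenol oxygen and a two-carbon nitrovinyl arm, compound 6. Cutting here and not at C3–C3a or C7a–O1 means that no bond to the crowded ring B is made in the stereo-determining step, that ring and stereocentres arise together, and that the chirality can sit in the leaving group of the one-carbon unit. Forward, the ylide of 14 must add to the nitroalkene carbon attached to ring B, and the phenoxide must then displace the sulfide at the same carbon. The chiral thiolane has to control the face of the ylide, and the trans relation has to follow from the addition–displacement sequence.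

**Nitrovinylphenol 6.** 6 is traced through its C=C bond to salicylaldehyde 5 (nitroaldol condensation), and 5 through the aryl–CHO bond to phenol 4. Ring B has a single free position ortho to the hydroxyl group, so the formyl group can only enter where it is needed. 4 is the mono-silyl ether of diol 3, the anti-Markovnikov hydration product of the allyl group of 1.

**Sulfonium salt 14.** 14 is cut at the S–CH2 bond into benzylic bromide 10 and thiolane 13. 10 derives from 7 by O-acylation (8), reduction (9) and bromination. A pivalate is preferred to an ether on the ring A oxygen for three reasons: it makes the benzylic sulfonium less prone to ionise, it makes the benzylic hydrogens more acidic, and it leaves in the final transesterification, so no hydrogenolysis is needed next to the benzylic C2–O1 bond. 13 is cut at both C–S bonds to dimesylate 12 of diol 11; two inversions turn the (2R,5R)-diol into the (2S,5S)-thiolane.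

## Alternatives that were turned down

**Alternative 1: ring contraction of a flavanone.**
- Disconnection: the C3–C3a bond, traced back to a 1,2-shift of ring B. The precursor is the (S)-flavanone A1, in which ring B is still bonded to the carbonyl carbon.
- Forward key step: PhI(OH)OTs (trivalent iodine) in acidified trimethyl orthoformate attacks the enol ether of A1 at C3. Ring B migrates from the former carbonyl carbon to C3 as iodobenzene leaves, the six-membered ring contracts, and the carbonyl carbon becomes the methyl ester of A2.
- For it: the C3 substituent arrives at the ester level, one hydride reduction from CH2OH, which is shorter than the nitro → acid → alcohol passage chosen here. The migration gives the trans ester. Oxidative ring contraction of flavanones is an established reaction class, which the chosen key step in its asymmetric form is not; on precedent for the bond-forming event this alternative is stronger.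
- Against it: everything depends on the single stereocentre of A1, and a 2-arylchromanone is configurationally fragile. Under the strongly acidic conditions it can open by retro-oxa-Michael reaction to the achiral enone and close again as the racemate. The electron-rich ring A can compete as migrating group, or the ring can simply be dehydrogenated, and both methoxy-rich rings are substrates for the iodane. A1 must first be made enantiopure from an ortho-acylated ring B phenol by aldol condensation and asymmetric cyclisation, which is no shorter than the preparation of 6 and 14.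
- Comparison: the chosen route keeps its stereocentres out of strong acid, builds the ring from two aldehyde-level fragments, and uses a recoverable chiral sulfide; it pays with two extra redox steps on the C3 arm.

**Alternative 2: three-component aryl migration–aldol.**
- Disconnection: C3–C3a and C2–C3, with O1–C2 left for a later ring closure.
- Forward key step: an aryl dialkylborane made from ring B adds to a diazoacetyl imide that carries an oxazolidinone auxiliary. Ring B migrates from boron to carbon as N2 leaves, and the boron enolate adds to an O-benzylated ring A aldehyde to give the syn aldol A3.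
- For it: two C–C bonds and both stereocentres from three simple pieces. Absolute control comes from an auxiliary whose aldol transition states are well understood; on this point it is stronger than the chosen route, whose sense and level of induction are extrapolated. The imide is one reduction from CH2OH.
- Against it: the migrating aryl group is ortho-substituted and electron-rich, and migration of a ring bond of the bicyclic borane cannot be excluded. Enolate geometry, and with it syn/anti, is fixed by the migration and not by a controlled enolisation. The furan ring is still open after the key step. Closing it needs substitution at the benzylic carbinol carbon by the ring B phenol, which with a para-alkoxyaryl group tends to run through a benzylic cation, so the C2 configuration made by the aldol is decided again. More protecting groups (acetal, benzyl ether, silyl ether, auxiliary) and more steps follow.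
- Comparison: the chosen route merges C–C formation, ring closure and both stereocentres in one step and needs no substitution of uncertain stereochemical course afterwards.

**Alternative 3: benzofuran by tandem arylation, stereocentres by hydrogenation.**
- Disconnection: C3–C3a and C7a–O1, both bonds from the furan ring to ring B; a β-keto ester carrying ring A supplies O1, C2 and C3.
- Forward key step: Pd2(dba)3 (zerovalent palladium) with Xantphos and Cs2CO3 couples the β-keto ester carbon with an aryl iodide of ring B and then the enolate oxygen with the neighbouring aryl triflate, giving the achiral benzofuran ester A4.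
- For it: convergent, robust cross-coupling with no stereochemical issue in the ring-forming step; in reliability of the ring construction it is stronger than the chosen route. The ester level at C3 is right, and the later source of chirality could in principle be catalytic.
- Against it: the key step creates no stereocentre. Both must come from enantioselective hydrogenation of a tetrasubstituted, aromatic furan double bond bearing an aryl and an ester group, a demanding substrate class without a general catalyst. The cis product of syn hydrogen addition must then be epimerised at C3. A dissolving-metal reduction would give the trans ester but racemic. The ring B partner needs iodide and triflate on adjacent carbons next to a methoxy group.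
- Comparison: the chosen route places its uncertainty in the step that forms the ring and has a resolution to fall back on at the acid stage; alternative 3 moves the uncertainty to a later step with less precedent.

Key step: step 11

Assumption: the facial bias of the 2,5-dimethylthiolanium benzylide towards the nitroalkene is taken to be the one it shows towards aldehydes (aryl group turned away from the ring, attack on the ylide face remote from the methyl group syn to the ylide carbon); on this basis the (2S,5S)-thiolane leads to (2S,3R).

## Route

Step 1
Reactants: 1 eugenol (4-allyl-2-methoxyphenol)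
Product: 3 4-(3-hydroxypropyl)-2-methoxyphenol, via bis-9-BBN adduct 2 (not isolated)
Conditions: 9-BBN (2.2 equiv), THF, 0 °C → rt; then NaOH (aq), H2O2, 0 °C → rt
Reagents that add atoms: hydrogen peroxide, OO
Why: Hydroboration–oxidation; the bulky borane places boron on the terminal carbon of the allyl group, and the second equivalent is taken up by the phenol O–H (as borinate, with loss of H2), which the alkaline peroxide work-up frees again.

Step 2
Reactants: 3 4-(3-hydroxypropyl)-2-methoxyphenol
Product: 4 4-[3-(tert-butyldimethylsilyloxy)propyl]-2-methoxyphenol
Conditions: TBSCl (1.05 equiv), imidazole, CH2Cl2/DMF, 0 °C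
Reagents that add atoms: tert-butyldimethylsilyl chloride, CC(C)(C)[Si](C)(C)Cl
Why: Chemoselective O-silylation; with imidazole as base the unhindered primary alcohol should react faster than the hydrogen-bonded, ortho-substituted guaiacol hydroxyl group, so one equivalent of chloride goes to the chain oxygen.

Step 3
Reactants: 4 4-[3-(tert-butyldimethylsilyloxy)propyl]-2-methoxyphenol
Product: 5 5-[3-(tert-butyldimethylsilyloxy)propyl]-2-hydroxy-3-methoxybenzaldehyde
Conditions: MgCl2, Et3N, (CH2O)n, MeCN, reflux
Reagents that add atoms: paraformaldehyde (formaldehyde), C=O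
Why: Magnesium-mediated ortho-formylation of a phenol: the chloromagnesium phenoxide ArOMgCl adds formaldehyde at the ortho carbon and a second formaldehyde takes up hydride from the resulting benzylic alkoxide. The para position is blocked and only one ortho position is free, so a single salicylaldehyde can form; the silyl ether is inert here.

Step 4
Reactants: 5 5-[3-(tert-butyldimethylsilyloxy)propyl]-2-hydroxy-3-methoxybenzaldehyde
Product: 6 4-[3-(tert-butyldimethylsilyloxy)propyl]-2-methoxy-6-[(E)-2-nitrovinyl]phenol
Conditions: CH3NO2, NH4OAc, 90 °C
Reagents that add atoms: nitromethane, C[N+](=O)[O-]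
Why: Henry (nitroaldol) condensation with loss of water gives the conjugated (E)-nitroalkene, the more stable isomer; the buffered medium spares the silyl ether and the free phenol needs no protection.

Step 5
Reactants: 7 vanillin
Product: 8 4-formyl-2-methoxyphenyl pivalate
Conditions: PivCl, Et3N, DMAP (cat.), CH2Cl2, 0 °C → rt
Reagents that add atoms: pivaloyl chloride, CC(C)(C)C(=O)Cl
Why: O-acylation of the phenol; the hindered aryl ester should withstand the carbonate base of the key step and the later borane, acid and fluoride steps, and it leaves by transesterification at the end.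

Step 6
Reactants: 8 4-formyl-2-methoxyphenyl pivalate
Product: 9 4-(hydroxymethyl)-2-methoxyphenyl pivalate
Conditions: NaBH4, THF/EtOH, 0 °C
Reagents that add atoms: none
Why: Chemoselective hydride reduction of the aldehyde; the hindered aryl ester is not attacked at 0 °C.

Step 7
Reactants: 9 4-(hydroxymethyl)-2-methoxyphenyl pivalate
Product: 10 4-(bromomethyl)-2-methoxyphenyl pivalate
Conditions: PBr3, CH2Cl2, 0 °C
Reagents that add atoms: phosphorus tribromide (PBr3), BrP(Br)Br
Why: The benzylic alcohol is converted into the bromide through its phosphite ester (SN2 by bromide); the acyloxy group keeps the ring from being so electron-rich that the bromide ionises and self-condenses.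

Step 8
Reactants: 11 (2R,5R)-hexane-2,5-diol
Product: 12 (2R,5R)-hexane-2,5-diyl dimethanesulfonate
Conditions: MsCl, Et3N, CH2Cl2, −20 → 0 °C
Reagents that add atoms: methanesulfonyl chloride, CS(=O)(=O)Cl
Why: Sulfonylation of both secondary alcohols at oxygen, with no change at the stereocentres.

Step 9
Reactants: 12 (2R,5R)-hexane-2,5-diyl dimethanesulfonate
Product: 13 (2S,5S)-2,5-dimethylthiolane
Conditions: Na2S·9H2O, DMSO, rt
Reagents that add atoms: sodium sulfide (Na2S), [Na+].[Na+].[S-2]
Why: Double SN2 displacement (intermolecular, then 5-exo-tet) inverts both centres, so the (2R,5R)-dimesylate gives the twofold-symmetric (2S,5S)-thiolane; the volatile sulfide is isolated by distillation.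

Step 10
Reactants: 10 4-(bromomethyl)-2-methoxyphenyl pivalate; 13 (2S,5S)-2,5-dimethylthiolane
Product: 14 (2S,5S)-1-[3-methoxy-4-(pivaloyloxy)benzyl]-2,5-dimethylthiolan-1-ium tetrafluoroborate
Conditions: AgBF4, CH2Cl2, 0 °C → rt, dark
Reagents that add atoms: silver tetrafluoroborate (AgBF4), [Ag+].F[B-](F)(F)F
Why: Halide abstraction by silver drives S-alkylation of the hindered sulfide and leaves a non-nucleophilic counter-ion that cannot take the benzyl group back. Because the thiolane is twofold-symmetric its two lone pairs are equivalent and a single sulfonium salt forms.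

Step 11
Reactants: 6 4-[3-(tert-butyldimethylsilyloxy)propyl]-2-methoxy-6-[(E)-2-nitrovinyl]phenol; 14 (2S,5S)-1-[3-methoxy-4-(pivaloyloxy)benzyl]-2,5-dimethylthiolan-1-ium tetrafluoroborate
Product: 17 (2S,3R)-5-[3-(tert-butyldimethylsilyloxy)propyl]-7-methoxy-2-[3-methoxy-4-(pivaloyloxy)phenyl]-3-(nitromethyl)-2,3-dihydrobenzofuran, via sulfonium ylide 15 (not isolated), via nitronate betaine 16 (not isolated)
Conditions: Cs2CO3 (1.5 equiv), MeCN, −20 °C → rt
Reagents that add atoms: none
Why: Proposed new method: Cs2CO3 turns 6 into its phenoxide and 14 into the benzylic ylide 15; the ylide carbon adds to the nitroalkene carbon attached to ring B (C2–C3) to give betaine 16, the phenoxide oxygen then displaces the thiolane at the benzylic carbon with inversion (O1–C2), and the nitronate is protonated by hydrogen carbonate or on work-up. The closest known reaction types are the formal [4+1] annulation of carbonyl-stabilised sulfonium ylides with 2-(2-nitrovinyl)phenols to trans-2,3-dihydrobenzofurans and, for the chiral reagent, the asymmetric epoxidation of aldehydes by 2,5-dimethylthiolanium benzylides; joining a chiral benzylic ylide with this acceptor is the untested part. The dihydrofuran ring closes in the 5-exo-tet mode. C2 is controlled by the thiolane: in the ylide the aryl group points away from the ring and the methyl group syn to the ylide carbon shields one face, so addition on the open face followed by inversion at C2 should give 2S with the (2S,5S)-auxiliary. C3 is set relative to C2 in the addition step (the two aryl groups apart) and by the faster closure of the betaine that leads to the trans ring. The step needs C-addition of the ylide to win over O-benzylation of the phenoxide by 14, and ring closure by phenoxide to win over O- or C-alkylation of the nitronate. The BF4 counter-ion, the electron-poor pivaloyloxy substituent on the benzylic group and the well-placed, more nucleophilic phenoxide should secure this.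

Step 12
Reactants: 17 (2S,3R)-5-[3-(tert-butyldimethylsilyloxy)propyl]-7-methoxy-2-[3-methoxy-4-(pivaloyloxy)phenyl]-3-(nitromethyl)-2,3-dihydrobenzofuran
Product: 18 (2S,3S)-5-[3-(tert-butyldimethylsilyloxy)propyl]-7-methoxy-2-[3-methoxy-4-(pivaloyloxy)phenyl]-2,3-dihydrobenzofuran-3-carboxylic acid
Conditions: NaNO2, AcOH, DMSO, 35 °C
Reagents that add atoms: sodium nitrite (NaNO2), O=N[O-].[Na+]; water, O
Why: Nitrite-mediated oxidation of a primary nitroalkane to the carboxylic acid (nitrolic acid, nitrile oxide, hydroxamic acid) in weakly acidic DMSO. C3, now α to the carboxyl group, is not deprotonated in this medium and the β-aryloxy group cannot be eliminated, so both stereocentres are kept (the descriptor at C3 changes only through the priority rules).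

Step 13
Reactants: 18 (2S,3S)-5-[3-(tert-butyldimethylsilyloxy)propyl]-7-methoxy-2-[3-methoxy-4-(pivaloyloxy)phenyl]-2,3-dihydrobenzofuran-3-carboxylic acid
Product: 19 (2S,3R)-5-[3-(tert-butyldimethylsilyloxy)propyl]-3-(hydroxymethyl)-7-methoxy-2-[3-methoxy-4-(pivaloyloxy)phenyl]-2,3-dihydrobenzofuran
Conditions: BH3·THF, THF, 0 °C → rt; then H2O
Reagents that add atoms: none
Why: Borane reduces the carboxylic acid through its acyloxyborane much faster than it touches the hindered aryl pivalate; no base is present, so C3 is not epimerised and the furan ring is not opened.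

Step 14
Reactants: 19 (2S,3R)-5-[3-(tert-butyldimethylsilyloxy)propyl]-3-(hydroxymethyl)-7-methoxy-2-[3-methoxy-4-(pivaloyloxy)phenyl]-2,3-dihydrobenzofuran
Product: 20 [(2S,3R)-5-[3-(tert-butyldimethylsilyloxy)propyl]-7-methoxy-2-[3-methoxy-4-(pivaloyloxy)phenyl]-2,3-dihydrobenzofuran-3-yl]methyl acetate
Conditions: Ac2O, pyridine, DMAP (cat.), CH2Cl2, 0 °C → rt
Reagents that add atoms: acetic anhydride, CC(=O)OC(C)=O
Why: Acylation of the only free hydroxyl group; the acetate masks the C3 arm during sulfation and leaves together with the pivalate.

Step 15
Reactants: 20 [(2S,3R)-5-[3-(tert-butyldimethylsilyloxy)propyl]-7-methoxy-2-[3-methoxy-4-(pivaloyloxy)phenyl]-2,3-dihydrobenzofuran-3-yl]methyl acetate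
Product: 21 [(2S,3R)-5-(3-hydroxypropyl)-7-methoxy-2-[3-methoxy-4-(pivaloyloxy)phenyl]-2,3-dihydrobenzofuran-3-yl]methyl acetate
Conditions: HF·pyridine, THF/pyridine, 0 °C → rt
Reagents that add atoms: none
Why: Fluoride cleavage of the primary silyl ether under buffered, non-basic conditions, so neither ester is cleaved and the acetate does not migrate.

Step 16
Reactants: 21 [(2S,3R)-5-(3-hydroxypropyl)-7-methoxy-2-[3-methoxy-4-(pivaloyloxy)phenyl]-2,3-dihydrobenzofuran-3-yl]methyl acetate
Product: 23 sodium 3-[(2S,3R)-3-(acetoxymethyl)-7-methoxy-2-[3-methoxy-4-(pivaloyloxy)phenyl]-2,3-dihydrobenzofuran-5-yl]propyl sulfate, via pyridinium sulfate 22 (not isolated)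
Conditions: SO3·pyridine, pyridine, rt; then NaHCO3 (aq)
Reagents that add atoms: sulfur trioxide–pyridine complex, O=S(=O)([O-])[n+]1ccccc1; sodium hydrogen carbonate (NaHCO3), [Na+].OC([O-])=O
Why: O-sulfation of the only free hydroxyl group by the amine–SO3 complex; exchange to the sodium salt makes the monoester stable to handling and chromatography.

Step 17
Reactants: 23 sodium 3-[(2S,3R)-3-(acetoxymethyl)-7-methoxy-2-[3-methoxy-4-(pivaloyloxy)phenyl]-2,3-dihydrobenzofuran-5-yl]propyl sulfate
Product: 25 3-[(2S,3R)-2-(4-hydroxy-3-methoxyphenyl)-3-(hydroxymethyl)-7-methoxy-2,3-dihydrobenzofuran-5-yl]propyl hydrogen sulfate, via disodium salt 24 (not isolated)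
Conditions: NaOMe, MeOH, 0 °C → rt; then HCl (aq) to pH 2, 0 °C; C18 desalting
Reagents that add atoms: none
Why: Zemplén transesterification cleaves the alkyl acetate and the aryl pivalate while the sulfate monoester anion is inert to methoxide. Brief cold acidification protonates phenoxide and sulfate, and reversed-phase desalting should give the free hydrogen sulfate; C2 and C3 carry no acidic hydrogen and are untouched.

## Compound list

1 | eugenol (4-allyl-2-methoxyphenol) | C=CCc1ccc(O)c(OC)c1 | starting material
2 | 9-{3-[4-(9-borabicyclo[3.3.1]nonan-9-yloxy)-3-methoxyphenyl]propyl}-9-borabicyclo[3.3.1]nonane (bis-9-BBN adduct) | COc1cc(CCCB2C3CCCC2CCC3)ccc1OB1C2CCCC1CCC2 | intermediate (not isolated)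
3 | 4-(3-hydroxypropyl)-2-methoxyphenol | COc1cc(CCCO)ccc1O | intermediate
4 | 4-[3-(tert-butyldimethylsilyloxy)propyl]-2-methoxyphenol | COc1cc(CCCO[Si](C)(C)C(C)(C)C)ccc1O | intermediate
5 | 5-[3-(tert-butyldimethylsilyloxy)propyl]-2-hydroxy-3-methoxybenzaldehyde | COc1cc(CCCO[Si](C)(C)C(C)(C)C)cc(C=O)c1O | intermediate
6 | 4-[3-(tert-butyldimethylsilyloxy)propyl]-2-methoxy-6-[(E)-2-nitrovinyl]phenol | COc1cc(CCCO[Si](C)(C)C(C)(C)C)cc(/C=C/[N+](=O)[O-])c1O | intermediate
7 | vanillin | COc1cc(C=O)ccc1O | starting material
8 | 4-formyl-2-methoxyphenyl pivalate | COc1cc(C=O)ccc1OC(=O)C(C)(C)C | intermediate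
9 | 4-(hydroxymethyl)-2-methoxyphenyl pivalate | COc1cc(CO)ccc1OC(=O)C(C)(C)C | intermediate
10 | 4-(bromomethyl)-2-methoxyphenyl pivalate | COc1cc(CBr)ccc1OC(=O)C(C)(C)C | intermediate
11 | (2R,5R)-hexane-2,5-diol | C[C@@H](O)CC[C@@H](C)O | starting material
12 | (2R,5R)-hexane-2,5-diyl dimethanesulfonate | C[C@@H](OS(C)(=O)=O)CC[C@@H](C)OS(C)(=O)=O | intermediate
13 | (2S,5S)-2,5-dimethylthiolane | C[C@H]1CC[C@H](C)S1 | intermediate
14 | (2S,5S)-1-[3-methoxy-4-(pivaloyloxy)benzyl]-2,5-dimethylthiolan-1-ium tetrafluoroborate | C[C@H]1CC[C@H](C)[S+]1Cc2ccc(OC(=O)C(C)(C)C)c(OC)c2.F[B-](F)(F)F | intermediate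
15 | sulfonium ylide of 14 (benzylic carbanion on the (2S,5S)-thiolanium) | C[C@H]1CC[C@H](C)[S+]1[CH-]c2ccc(OC(=O)C(C)(C)C)c(OC)c2 | intermediate (not isolated)
16 | nitronate betaine: Cs+ phenoxide of the open-chain adduct with nitronate at the C3 arm and the thiolanium still on the benzylic carbon | COc1cc(CCCO[Si](C)(C)C(C)(C)C)cc([C@H](C=[N+]([O-])[O-])[C@H](c2ccc(OC(=O)C(C)(C)C)c(OC)c2)[S+]3[C@@H](C)CC[C@@H]3C)c1[O-].[Cs+] | intermediate (not isolated)
17 | (2S,3R)-5-[3-(tert-butyldimethylsilyloxy)propyl]-7-methoxy-2-[3-methoxy-4-(pivaloyloxy)phenyl]-3-(nitromethyl)-2,3-dihydrobenzofuran | COc1cc([C@H]2Oc3c(OC)cc(CCCO[Si](C)(C)C(C)(C)C)cc3[C@@H]2C[N+](=O)[O-])ccc1OC(=O)C(C)(C)C | intermediate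
18 | (2S,3S)-5-[3-(tert-butyldimethylsilyloxy)propyl]-7-methoxy-2-[3-methoxy-4-(pivaloyloxy)phenyl]-2,3-dihydrobenzofuran-3-carboxylic acid | COc1cc([C@H]2Oc3c(OC)cc(CCCO[Si](C)(C)C(C)(C)C)cc3[C@@H]2C(=O)O)ccc1OC(=O)C(C)(C)C | intermediate
19 | (2S,3R)-5-[3-(tert-butyldimethylsilyloxy)propyl]-3-(hydroxymethyl)-7-methoxy-2-[3-methoxy-4-(pivaloyloxy)phenyl]-2,3-dihydrobenzofuran | COc1cc([C@H]2Oc3c(OC)cc(CCCO[Si](C)(C)C(C)(C)C)cc3[C@@H]2CO)ccc1OC(=O)C(C)(C)C | intermediate
20 | [(2S,3R)-5-[3-(tert-butyldimethylsilyloxy)propyl]-7-methoxy-2-[3-methoxy-4-(pivaloyloxy)phenyl]-2,3-dihydrobenzofuran-3-yl]methyl acetate | COc1cc([C@H]2Oc3c(OC)cc(CCCO[Si](C)(C)C(C)(C)C)cc3[C@@H]2COC(C)=O)ccc1OC(=O)C(C)(C)C | intermediate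
21 | [(2S,3R)-5-(3-hydroxypropyl)-7-methoxy-2-[3-methoxy-4-(pivaloyloxy)phenyl]-2,3-dihydrobenzofuran-3-yl]methyl acetate | COc1cc([C@H]2Oc3c(OC)cc(CCCO)cc3[C@@H]2COC(C)=O)ccc1OC(=O)C(C)(C)C | intermediate
22 | pyridinium 3-[(2S,3R)-3-(acetoxymethyl)-7-methoxy-2-[3-methoxy-4-(pivaloyloxy)phenyl]-2,3-dihydrobenzofuran-5-yl]propyl sulfate | COc1cc([C@H]2Oc3c(OC)cc(CCCOS(=O)(=O)[O-])cc3[C@@H]2COC(C)=O)ccc1OC(=O)C(C)(C)C.c1cc[nH+]cc1 | intermediate (not isolated)
23 | sodium 3-[(2S,3R)-3-(acetoxymethyl)-7-methoxy-2-[3-methoxy-4-(pivaloyloxy)phenyl]-2,3-dihydrobenzofuran-5-yl]propyl sulfate | COc1cc([C@H]2Oc3c(OC)cc(CCCOS(=O)(=O)[O-])cc3[C@@H]2COC(C)=O)ccc1OC(=O)C(C)(C)C.[Na+] | intermediate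
24 | disodium salt of the target (sodium phenoxide, sodium alkyl sulfate) | COc1cc([C@H]2Oc3c(OC)cc(CCCOS(=O)(=O)[O-])cc3[C@@H]2CO)ccc1[O-].[Na+].[Na+] | intermediate (not isolated)
25 | 3-[(2S,3R)-2-(4-hydroxy-3-methoxyphenyl)-3-(hydroxymethyl)-7-methoxy-2,3-dihydrobenzofuran-5-yl]propyl hydrogen sulfate | COc1cc([C@H]2Oc3c(OC)cc(CCCOS(=O)(=O)O)cc3[C@@H]2CO)ccc1O | target

## Step count and least certain steps

Total step count: 17. Longest linear sequence: 11 steps (1 → 25 through steps 1–4 and 11–17; the branch from 7 through steps 5–7, 10 and 11–17 is equally long).

**Step 11 (key step, proposed new method).**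
- What may go wrong: poor facial selectivity at the ylide carbon, because the bias known for aldehydes need not carry over to a nitroalkene acceptor and reversible addition could erode it. The phenoxide of 6 forms long before the ylide and could be O-benzylated by 14. Closure could also be incompletely trans-selective.
- Fallback (known chemistry), from 10 and 6, returning at 18: bromide 10 is S-alkylated with tetrahydrothiophene (AgBF4, CH2Cl2) to the achiral salt 1-[3-methoxy-4-(pivaloyloxy)benzyl]thiolan-1-ium tetrafluoroborate F1. F1 and 6 with Cs2CO3 in MeCN undergo the racemic annulation, the known reaction class with no demand on facial control, to the racemic trans-3-(nitromethyl)dihydrobenzofuran F2. NaNO2/AcOH/DMSO as in step 12 gives the racemic trans carboxylic acid F3. Crystallisation with one enantiomer of 1-phenylethylamine gives the 1-phenylethylammonium salt of the (2S,3S)-acid F4; the enantiomer that gives the less soluble salt of the wanted acid is used. Dilute acid then liberates 18.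

**Step 12 (nitro → acid).**
- What may go wrong: loss of the silyl ether in the acetic acid medium, slow conversion, or nitrosation of the electron-rich ring B.
- Fallback, from 17, returning at 19: a Nef-type route. The nitronate of 17 (DBU, MeCN/acetone, −20 °C) is oxidised with dimethyldioxirane to (2S,3S)-5-[3-(tert-butyldimethylsilyloxy)propyl]-7-methoxy-2-[3-methoxy-4-(pivaloyloxy)phenyl]-2,3-dihydrobenzofuran-3-carbaldehyde F5. F5 is reduced at once with NaBH4 at −20 °C to 19. The aldehyde is kept cold and is not stored, because β-elimination of the aryloxy group is its weak point.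

**Step 10 (sulfonium salt).**
- What may go wrong: sluggish S-alkylation of the hindered, volatile thiolane, and silver-promoted self-condensation of the benzylic bromide.
- Fallback, from 9 and 13, returning at 14: acid-promoted dehydrative S-alkylation of the sulfide by the benzylic alcohol (HBF4·OEt2, CH2Cl2, 0 °C), which needs neither bromide nor silver and makes no new compound (F0).

**Step 3 (ortho-formylation).**
- What may go wrong: slow formylation because the neighbouring methoxy group chelates magnesium, and condensation of the product with formaldehyde and phenol to diarylmethanes.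
- Fallback, from 4, returning at 5: ortho-bromination (NBS, CH2Cl2, −20 °C; the hydroxyl group directs to its only free ortho position) to 2-bromo-6-methoxy-4-[3-(tert-butyldimethylsilyloxy)propyl]phenol F6. O-deprotonation with MeLi, bromine–lithium exchange with t-BuLi (THF, −78 °C) and a DMF quench then give 5.

**Step 2 (selective silylation).**
- What may go wrong: competing silylation of the phenol, giving a mixture of mono- and bis-silyl ethers.
- Fallback, from 3, returning at 4: exhaustive silylation (TBSCl 2.5 equiv, imidazole, DMF) to the bis-silyl ether tert-butyl{3-[4-(tert-butyldimethylsilyloxy)-3-methoxyphenyl]propoxy}dimethylsilane F7, then selective cleavage of the aryl silyl ether with K2CO3 in MeOH at rt to 4.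

## Further compounds

F1 | step 11 | 1-[3-methoxy-4-(pivaloyloxy)benzyl]thiolan-1-ium tetrafluoroborate | COc1cc(C[S+]2CCCC2)ccc1OC(=O)C(C)(C)C.F[B-](F)(F)F
F2 | step 11 | racemic trans-5-[3-(tert-butyldimethylsilyloxy)propyl]-7-methoxy-2-[3-methoxy-4-(pivaloyloxy)phenyl]-3-(nitromethyl)-2,3-dihydrobenzofuran (both enantiomers written) | COc1cc([C@H]2Oc3c(OC)cc(CCCO[Si](C)(C)C(C)(C)C)cc3[C@@H]2C[N+](=O)[O-])ccc1OC(=O)C(C)(C)C.COc1cc([C@@H]2Oc3c(OC)cc(CCCO[Si](C)(C)C(C)(C)C)cc3[C@H]2C[N+](=O)[O-])ccc1OC(=O)C(C)(C)C
F3 | step 11 | racemic trans-5-[3-(tert-butyldimethylsilyloxy)propyl]-7-methoxy-2-[3-methoxy-4-(pivaloyloxy)phenyl]-2,3-dihydrobenzofuran-3-carboxylic acid (both enantiomers written) | COc1cc([C@H]2Oc3c(OC)cc(CCCO[Si](C)(C)C(C)(C)C)cc3[C@@H]2C(=O)O)ccc1OC(=O)C(C)(C)C.COc1cc([C@@H]2Oc3c(OC)cc(CCCO[Si](C)(C)C(C)(C)C)cc3[C@H]2C(=O)O)ccc1OC(=O)C(C)(C)C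
F4 | step 11 | 1-phenylethylammonium (2S,3S)-5-[3-(tert-butyldimethylsilyloxy)propyl]-7-methoxy-2-[3-methoxy-4-(pivaloyloxy)phenyl]-2,3-dihydrobenzofuran-3-carboxylate (one enantiomer of the amine, written without its configuration) | COc1cc([C@H]2Oc3c(OC)cc(CCCO[Si](C)(C)C(C)(C)C)cc3[C@@H]2C(=O)[O-])ccc1OC(=O)C(C)(C)C.CC([NH3+])c1ccccc1
F5 | step 12 | (2S,3S)-5-[3-(tert-butyldimethylsilyloxy)propyl]-7-methoxy-2-[3-methoxy-4-(pivaloyloxy)phenyl]-2,3-dihydrobenzofuran-3-carbaldehyde | COc1cc([C@H]2Oc3c(OC)cc(CCCO[Si](C)(C)C(C)(C)C)cc3[C@@H]2C=O)ccc1OC(=O)C(C)(C)C
F0 | step 10 | none | none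
F6 | step 3 | 2-bromo-6-methoxy-4-[3-(tert-butyldimethylsilyloxy)propyl]phenol | COc1cc(CCCO[Si](C)(C)C(C)(C)C)cc(Br)c1O
F7 | step 2 | tert-butyl{3-[4-(tert-butyldimethylsilyloxy)-3-methoxyphenyl]propoxy}dimethylsilane | COc1cc(CCCO[Si](C)(C)C(C)(C)C)ccc1O[Si](C)(C)C(C)(C)C
A1 | alternative 1 | (S)-2-(4-acetoxy-3-methoxyphenyl)-6-[3-(tert-butyldiphenylsilyloxy)propyl]-8-methoxychroman-4-one | COc1cc([C@@H]2CC(=O)c3cc(CCCO[Si](c4ccccc4)(c5ccccc5)C(C)(C)C)cc(OC)c3O2)ccc1OC(C)=O
A2 | alternative 1 | methyl (2S,3S)-2-(4-acetoxy-3-methoxyphenyl)-5-[3-(tert-butyldiphenylsilyloxy)propyl]-7-methoxy-2,3-dihydrobenzofuran-3-carboxylate (trans) | COc1cc([C@H]2Oc3c(OC)cc(CCCO[Si](c4ccccc4)(c5ccccc5)C(C)(C)C)cc3[C@@H]2C(=O)OC)ccc1OC(C)=O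
A3 | alternative 2 | syn aldol imide: 4-benzyl-3-{3-[4-(benzyloxy)-3-methoxyphenyl]-3-hydroxy-2-[5-(3-(tert-butyldiphenylsilyloxy)propyl)-3-methoxy-2-(methoxymethoxy)phenyl]propanoyl}oxazolidin-2-one, configuration as in the SMILES | COc1cc([C@@H](O)[C@@H](C(=O)N2[C@@H](Cc3ccccc3)COC2=O)c4cc(CCCO[Si](c5ccccc5)(c6ccccc6)C(C)(C)C)cc(OC)c4OCOC)ccc1OCc7ccccc7
A4 | alternative 3 | methyl 2-[4-(benzyloxy)-3-methoxyphenyl]-5-[3-(tert-butyldimethylsilyloxy)propyl]-7-methoxybenzofuran-3-carboxylate | COC(=O)c1c(-c2ccc(OCc3ccccc3)c(OC)c2)oc4c(OC)cc(CCCO[Si](C)(C)C(C)(C)C)cc14
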